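The route rests on disconnecting the C2–C3 bond of each dihydropyranone ring (ring C of both flavanone units), which turns the biflavanone into an open bis(benzyl aryl ether) carrying two α-diazoketones. One operation, a twofold enantioselective dirhodium-carbenoid C–H insertion, closes both heterocycles and sets both (S)-configured C2 centres. The step exploits the ring oxygen O1: it occupies the position where the usual five-ring insertion would occur, so the only C–H within reach is the benzylic, O1-activated C2–H. The precursor is assembled from a Chan–Lam-derived diaryl ether and two silylated phloroacetophenones by Mitsunobu etherification and detrifluoroacetylative diazo transfer.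

Key step: step 8

Convention: unit 1 is the 7-methoxyflavanone half and unit 2 is the 5,7-dihydroxyflavanone half; in each unit ring A is the phloroglucinol-derived benzene ring, ring C the dihydropyranone ring and ring B the 2-aryl ring; O1, C2, C3 and C4 are the atoms of ring C in flavanone numbering; TIPS = triisopropylsilyl; Rh2(PTTL)4 = dirhodium tetrakis(N-phthaloyl-tert-leucinate).

Assumption: the enantiomer of Rh2(PTTL)4 is chosen so that it selects the benzylic hydrogen that leads to (S)-configured C2.

Step 1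
Reactants: 1 4-(benzyloxy)-3-hydroxybenzaldehyde; 2 [4-(hydroxymethyl)phenyl]boronic acid
Product: 3 4-(benzyloxy)-3-[4-(hydroxymethyl)phenoxy]benzaldehyde
Conditions: Cu(OAc)2 (1 equiv), pyridine (5 equiv), 4 Å molecular sieves, CH2Cl2, air, rt; 2 in excess
Reagents that add atoms: none
Why: Chan–Lam oxidative C–O coupling, in which the phenol is transferred to copper far faster than the aliphatic benzylic alcohol of 2 and the aldehyde is inert, so that a diaryl ether with one CHO and one CH2OH terminus should result.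

Step 2
Reactants: 4 1-(2,4,6-trihydroxyphenyl)ethan-1-one (phloroacetophenone)
Product: 5 1-[2-hydroxy-4,6-bis(triisopropylsilyloxy)phenyl]ethan-1-one
Conditions: TIPSCl (2.1 equiv), imidazole (4 equiv), DMF, 0 °C to rt
Reagents that add atoms: triisopropylsilyl chloride (TIPSCl), CC(C)[Si](Cl)(C(C)C)C(C)C
Why: Imidazole-mediated silyl ether formation should take the non-chelated 4-OH and one of the two equivalent ortho OH groups, while the last phenol stays locked in a hydrogen bond to the acetyl carbonyl.

Step 3
Reactants: 3 4-(benzyloxy)-3-[4-(hydroxymethyl)phenoxy]benzaldehyde; 5 1-[2-hydroxy-4,6-bis(triisopropylsilyloxy)phenyl]ethan-1-one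
Product: 6 3-[4-({2-acetyl-3,5-bis(triisopropylsilyloxy)phenoxy}methyl)phenoxy]-4-(benzyloxy)benzaldehyde
Conditions: PPh3, DIAD, THF, 0 °C to rt
Reagents that add atoms: none
Why: Mitsunobu etherification, in which the ortho-acyl phenol displaces the activated primary benzylic oxyphosphonium group under base-free conditions that should spare the aryl silyl ethers and the aldehyde.

Step 4
Reactants: 6 3-[4-({2-acetyl-3,5-bis(triisopropylsilyloxy)phenoxy}methyl)phenoxy]-4-(benzyloxy)benzaldehyde
Product: 7 1-{2-[(4-{2-(benzyloxy)-5-(hydroxymethyl)phenoxy}phenyl)methoxy]-4,6-bis(triisopropylsilyloxy)phenyl}ethan-1-one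
Conditions: NaBH4, THF/MeOH, −10 °C, short reaction time
Reagents that add atoms: none
Why: Chemoselective borohydride reduction, since the aryl aldehyde should be reduced far faster than the doubly ortho-substituted, electron-rich aryl methyl ketone.

Step 5
Reactants: 8 1-(2,6-dihydroxy-4-methoxyphenyl)ethan-1-one
Product: 9 1-[2-hydroxy-4-methoxy-6-(triisopropylsilyloxy)phenyl]ethan-1-one
Conditions: TIPSCl (1.05 equiv), imidazole, DMF, 0 °C
Reagents that add atoms: triisopropylsilyl chloride (TIPSCl), CC(C)[Si](Cl)(C(C)C)C(C)C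
Why: Monosilylation of one of two equivalent phenols, after which the remaining OH is chelated to the acetyl group and should resist a second silylation.

Step 6
Reactants: 7 1-{2-[(4-{2-(benzyloxy)-5-(hydroxymethyl)phenoxy}phenyl)methoxy]-4,6-bis(triisopropylsilyloxy)phenyl}ethan-1-one; 9 1-[2-hydroxy-4-methoxy-6-(triisopropylsilyloxy)phenyl]ethan-1-one
Product: 10 bis(methyl ketone) in which ring A of unit 1 (2-acetyl-5-methoxy-3-TIPSO-phenoxy) and ring A of unit 2 (2-acetyl-3,5-bis-TIPSO-phenoxy) are each bound through an OCH2 group to ring B of the same unit within the diaryl ether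
Conditions: PPh3, DIAD, THF, 0 °C to rt
Reagents that add atoms: none
Why: Second Mitsunobu etherification, now at the electron-rich benzylic alcohol on ring B of unit 1, which should proceed as in step 3 and leave both ketones and all silyl ethers untouched.

Step 7
Reactants: 10 bis(methyl ketone)
Product: 12 bis(α-diazoketone) corresponding to 10, via bis(trifluoroacetylmethyl ketone) 11 (not isolated)
Conditions: LiHMDS (2.4 equiv), THF, −78 °C; CF3CO2CH2CF3 (2.6 equiv), −78 °C; aq. HCl work-up; then p-ABSA (3 equiv), Et3N (3 equiv), H2O (2 equiv), MeCN, rt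
Reagents that add atoms: 4-acetamidobenzenesulfonyl azide (p-ABSA), CC(=O)Nc1ccc(cc1)S(=O)(=O)N=[N+]=[N-] (the two nitrogen atoms of each diazo group); 2,2,2-trifluoroethyl trifluoroacetate, O=C(OCC(F)(F)F)C(F)(F)F (the trifluoroacetyl groups of 11 only)
Why: Detrifluoroacetylative diazo transfer, a variant of the Regitz diazo transfer, in which kinetic enolisation and trifluoroacetylation activate each methyl ketone and the sulfonyl azide then delivers N2 with loss of the trifluoroacetyl group; the low temperature and the bulk of TIPS should prevent silyl migration to the enolate oxygen.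

Step 8
Reactants: 12 bis(α-diazoketone)
Product: 15 (2S,2''S)-4'-O-benzyl-5,5'',7''-tris-O-(triisopropylsilyl)-7-O-methyltetrahydroochnaflavone, via unit-2-cyclised mono(diazoketone) 13 (not isolated), via unit-1-cyclised mono(diazoketone) 14 (not isolated)
Conditions: Rh2(PTTL)4 (2 mol %) of the enantiomeric series that gives the (S,S)-product, CH2Cl2, slow addition of 12 by syringe pump to high dilution, 0 °C to rt
Reagents that add atoms: none
Why: Each diazoketone loses N2 at the chiral dirhodium tetracarboxylate to give an electrophilic carbenoid of divalent rhodium whose carbon (the future C3) inserts into the benzylic, ether-activated C–H of the neighbouring ArO–CH2–Ar' group (the future C2) through a three-centre, hydride-transfer-like transition state, so that the C2–C3 and C3–H bonds form together; the two diazoketones react independently and in either order (through 13 or 14). The closest known reaction type is the dirhodium-carboxylate-catalysed intramolecular C–H insertion of 2-alkoxyaryl α-diazoketones to chroman-4-ones, applied here twice in one molecule. Ring C of each unit closes as a six-membered dihydropyranone by 1,6-insertion, and a five-ring alternative does not exist because the fifth atom from the carbenoid carbon is O1, which bears no hydrogen. Each new stereocentre (C2 of unit 1 and C2 of unit 2) is set by the chiral ligand sphere of the catalyst, which selects one of the two enantiotopic benzylic hydrogens; because both centres are set independently by the same catalyst, most of the wrong-sense events end in a diastereomer and not in the enantiomer, which should raise the enantiomeric purity of the (S,S)-product. The step needs insertion to win over oxonium-ylide formation at O1 with [1,2]-benzyl shift and over any reaction at the second ortho oxygen; the weak basicity of an aryl ether oxygen conjugated to the acyl-bearing ring, the hydridic character of a C–H that is benzylic, α to oxygen and para to an oxygen donor, the TIPS group on the other ortho oxygen (no α-C–H, shielded oxygen) and slow addition at high dilution should secure this.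

Step 9
Reactants: 15 (2S,2''S)-4'-O-benzyl-5,5'',7''-tris-O-(triisopropylsilyl)-7-O-methyltetrahydroochnaflavone
Product: 16 (2S,2''S)-4'-O-benzyl-7-O-methyltetrahydroochnaflavone
Conditions: TBAF (3.5 equiv), AcOH (3.5 equiv), THF, 0 °C
Reagents that add atoms: none
Why: Fluoride-mediated cleavage of the three aryl silyl ethers, buffered with acetic acid so that each phenoxide is protonated at once and base-induced retro-oxa-Michael opening of the flavanone rings (loss of configuration at C2) should not occur.

Step 10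
Reactants: 16 (2S,2''S)-4'-O-benzyl-7-O-methyltetrahydroochnaflavone
Product: 17 7-O-methyltetrahydroochnaflavone, (2S,2''S)
Conditions: H2 (1 atm), 10% Pd/C, EtOAc/MeOH, rt, stopped after uptake of one equivalent
Reagents that add atoms: none
Why: Hydrogenolysis of the aryl benzyl ether under neutral conditions, which should spare the C4 carbonyl groups and the ring C2–O1 bonds and leave both stereocentres untouched.

Compound list
1 | 4-(benzyloxy)-3-hydroxybenzaldehyde | O=Cc1ccc(OCc2ccccc2)c(O)c1 | starting material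
2 | [4-(hydroxymethyl)phenyl]boronic acid | OCc1ccc(B(O)O)cc1 | starting material
3 | 4-(benzyloxy)-3-[4-(hydroxymethyl)phenoxy]benzaldehyde | O=Cc1ccc(OCc2ccccc2)c(Oc2ccc(CO)cc2)c1 | intermediate
4 | 1-(2,4,6-trihydroxyphenyl)ethan-1-one | CC(=O)c1c(O)cc(O)cc1O | starting material
5 | 1-[2-hydroxy-4,6-bis(triisopropylsilyloxy)phenyl]ethan-1-one | CC(=O)c1c(O)cc(O[Si](C(C)C)(C(C)C)C(C)C)cc1O[Si](C(C)C)(C(C)C)C(C)C | intermediate
6 | 3-[4-({2-acetyl-3,5-bis(triisopropylsilyloxy)phenoxy}methyl)phenoxy]-4-(benzyloxy)benzaldehyde | O=Cc1ccc(OCc2ccccc2)c(Oc2ccc(COc3cc(O[Si](C(C)C)(C(C)C)C(C)C)cc(O[Si](C(C)C)(C(C)C)C(C)C)c3C(C)=O)cc2)c1 | intermediate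
7 | 1-{2-[(4-{2-(benzyloxy)-5-(hydroxymethyl)phenoxy}phenyl)methoxy]-4,6-bis(triisopropylsilyloxy)phenyl}ethan-1-one | OCc1ccc(OCc2ccccc2)c(Oc2ccc(COc3cc(O[Si](C(C)C)(C(C)C)C(C)C)cc(O[Si](C(C)C)(C(C)C)C(C)C)c3C(C)=O)cc2)c1 | intermediate
8 | 1-(2,6-dihydroxy-4-methoxyphenyl)ethan-1-one | CC(=O)c1c(O)cc(OC)cc1O | starting material
9 | 1-[2-hydroxy-4-methoxy-6-(triisopropylsilyloxy)phenyl]ethan-1-one | CC(=O)c1c(O)cc(OC)cc1O[Si](C(C)C)(C(C)C)C(C)C | intermediate
10 | 1-{2-[(3-{4-[(2-acetyl-3,5-bis(triisopropylsilyloxy)phenoxy)methyl]phenoxy}-4-(benzyloxy)phenyl)methoxy]-4-methoxy-6-(triisopropylsilyloxy)phenyl}ethan-1-one, the bis(methyl ketone) | COc1cc(OCc2ccc(OCc3ccccc3)c(Oc3ccc(COc4cc(O[Si](C(C)C)(C(C)C)C(C)C)cc(O[Si](C(C)C)(C(C)C)C(C)C)c4C(C)=O)cc3)c2)c(C(C)=O)c(O[Si](C(C)C)(C(C)C)C(C)C)c1 | intermediate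
11 | bis(4,4,4-trifluoro-1,3-diketone): both acetyl groups of 10 changed into C(=O)CH2C(=O)CF3 | COc1cc(OCc2ccc(OCc3ccccc3)c(Oc3ccc(COc4cc(O[Si](C(C)C)(C(C)C)C(C)C)cc(O[Si](C(C)C)(C(C)C)C(C)C)c4C(=O)CC(=O)C(F)(F)F)cc3)c2)c(C(=O)CC(=O)C(F)(F)F)c(O[Si](C(C)C)(C(C)C)C(C)C)c1 | intermediate
12 | bis(α-diazoketone): both acetyl groups of 10 changed into C(=O)CH=N2 | COc1cc(OCc2ccc(OCc3ccccc3)c(Oc3ccc(COc4cc(O[Si](C(C)C)(C(C)C)C(C)C)cc(O[Si](C(C)C)(C(C)C)C(C)C)c4C(=O)C=[N+]=[N-])cc3)c2)c(C(=O)C=[N+]=[N-])c(O[Si](C(C)C)(C(C)C)C(C)C)c1 | intermediate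
13 | mono(diazoketone) with ring C of unit 2 closed, (S) at C2 of unit 2, diazoketone of unit 1 still open | COc1cc(OCc2ccc(OCc3ccccc3)c(Oc3ccc([C@@H]4CC(=O)c5c(O[Si](C(C)C)(C(C)C)C(C)C)cc(O[Si](C(C)C)(C(C)C)C(C)C)cc5O4)cc3)c2)c(C(=O)C=[N+]=[N-])c(O[Si](C(C)C)(C(C)C)C(C)C)c1 | intermediate
14 | mono(diazoketone) with ring C of unit 1 closed, (S) at C2 of unit 1, diazoketone of unit 2 still open | COc1cc(O[Si](C(C)C)(C(C)C)C(C)C)c2c(c1)O[C@H](c1ccc(OCc3ccccc3)c(Oc3ccc(COc4cc(O[Si](C(C)C)(C(C)C)C(C)C)cc(O[Si](C(C)C)(C(C)C)C(C)C)c4C(=O)C=[N+]=[N-])cc3)c1)CC2=O | intermediate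
15 | (2S,2''S)-4'-O-benzyl-5,5'',7''-tris-O-(triisopropylsilyl)-7-O-methyltetrahydroochnaflavone | COc1cc(O[Si](C(C)C)(C(C)C)C(C)C)c2c(c1)O[C@H](c1ccc(OCc3ccccc3)c(Oc3ccc([C@@H]4CC(=O)c5c(O[Si](C(C)C)(C(C)C)C(C)C)cc(O[Si](C(C)C)(C(C)C)C(C)C)cc5O4)cc3)c1)CC2=O | intermediate
16 | (2S,2''S)-4'-O-benzyl-7-O-methyltetrahydroochnaflavone | COc1cc(O)c2c(c1)O[C@H](c1ccc(OCc3ccccc3)c(Oc3ccc([C@@H]4CC(=O)c5c(O)cc(O)cc5O4)cc3)c1)CC2=O | intermediate
17 | 7-O-methyltetrahydroochnaflavone, (2S,2''S) | COc1cc(O)c2c(c1)O[C@H](c1ccc(O)c(Oc3ccc([C@@H]4CC(=O)c5c(O)cc(O)cc5O4)cc3)c1)CC2=O | target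

Total step count: 10.
Longest linear sequence: 8 steps (steps 1, 3, 4, 6, 7, 8, 9, 10 from 1 and 2; equally steps 2, 3, 4, 6, 7, 8, 9, 10 from 4).

Steps most likely to fail

Step 8. The carbenoid may be diverted into oxonium-ylide formation at O1 followed by [1,2]-benzyl migration, or the catalyst may discriminate the two enantiotopic benzylic hydrogens too weakly, so that diastereomers accumulate that are hard to remove. The fallback gives up the carbenoid closure and forms both rings by O1–C2 bond formation; it sets out from 3 (with 8) and comes back at 16. Claisen–Schmidt condensation of 3 with 8 (KOH, EtOH/H2O, rt) should give the chalcone alcohol F1. Oxidation with MnO2 (CH2Cl2) should give the chalcone aldehyde F2. A second Claisen–Schmidt condensation with commercial 2'-hydroxy-4',6'-bis(methoxymethoxy)acetophenone should give the bis-chalcone F3. Treatment with HCl/MeOH (loss of both methoxymethyl groups) and then NaOAc in refluxing EtOH (twofold oxa-Michael cyclisation) should give the stereoisomer mixture F4 of the 4'-O-benzyl biflavanone. The (2S,2''S)-isomer 16 is taken from F4 by preparative HPLC on a polysaccharide chiral stationary phase and enters step 10.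

Step 7. Under the strongly basic enolisation the ortho silyl group may migrate from the phenol oxygen to the enolate oxygen, and the twofold acylation may stay incomplete. The fallback avoids enolates; it sets out from 10 and comes back at 12. Riley oxidation (SeO2, dioxane/H2O, 90 °C) should give the bis(arylglyoxal) F5. Condensation with p-toluenesulfonyl hydrazide (2 equiv, MeOH, 0 °C) at the two aldehyde carbons should give the bis(glyoxal monotosylhydrazone) F6. Bamford–Stevens-type elimination of sulfinate with Et3N (CH2Cl2, rt) should then give 12.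

Step 3. Activation and displacement may be sluggish because the phenol is weakly acidic and locked in a hydrogen bond, so that the reduced azodicarboxylate is alkylated instead. The fallback replaces the redox condensation by an alkylation of the phenoxide; it sets out from 3 and comes back at 6. Appel bromination (CBr4, PPh3, CH2Cl2, 0 °C) should give the benzylic bromide F7, and Williamson etherification with 5 (K2CO3, acetone, rt to 40 °C) should give 6.

Further compounds
F1 | step 8 | (E)-3-{4-(benzyloxy)-3-[4-(hydroxymethyl)phenoxy]phenyl}-1-(2,6-dihydroxy-4-methoxyphenyl)prop-2-en-1-one, the chalcone alcohol | COc1cc(O)c(C(=O)/C=C/c2ccc(OCc3ccccc3)c(Oc3ccc(CO)cc3)c2)c(O)c1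
F2 | step 8 | 4-{2-(benzyloxy)-5-[(E)-3-(2,6-dihydroxy-4-methoxyphenyl)-3-oxoprop-1-enyl]phenoxy}benzaldehyde, the chalcone aldehyde | COc1cc(O)c(C(=O)/C=C/c2ccc(OCc3ccccc3)c(Oc3ccc(C=O)cc3)c2)c(O)c1
F3 | step 8 | bis-chalcone whose unit 1 carries a 2',6'-dihydroxy-4'-methoxyphenyl ketone and whose unit 2 carries a 2'-hydroxy-4',6'-bis(methoxymethoxy)phenyl ketone, both enones (E) | COc1cc(O)c(C(=O)/C=C/c2ccc(OCc3ccccc3)c(Oc3ccc(/C=C/C(=O)c4c(O)cc(OCOC)cc4OCOC)cc3)c2)c(O)c1
F4 | step 8 | 4'-O-benzyl-7-O-methyltetrahydroochnaflavone as the mixture of all stereoisomers at C2 and C2'' | COc1cc(O)c2c(c1)OC(c1ccc(OCc3ccccc3)c(Oc3ccc(C4CC(=O)c5c(O)cc(O)cc5O4)cc3)c1)CC2=O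
F5 | step 7 | bis(arylglyoxal): both acetyl groups of 10 changed into C(=O)CHO | COc1cc(OCc2ccc(OCc3ccccc3)c(Oc3ccc(COc4cc(O[Si](C(C)C)(C(C)C)C(C)C)cc(O[Si](C(C)C)(C(C)C)C(C)C)c4C(=O)C=O)cc3)c2)c(C(=O)C=O)c(O[Si](C(C)C)(C(C)C)C(C)C)c1
F6 | step 7 | bis(glyoxal monotosylhydrazone): both acetyl groups of 10 changed into C(=O)CH=N–NHTs, (E) at each C=N | COc1cc(OCc2ccc(OCc3ccccc3)c(Oc3ccc(COc4cc(O[Si](C(C)C)(C(C)C)C(C)C)cc(O[Si](C(C)C)(C(C)C)C(C)C)c4C(=O)/C=N/NS(=O)(=O)c4ccc(C)cc4)cc3)c2)c(C(=O)/C=N/NS(=O)(=O)c2ccc(C)cc2)c(O[Si](C(C)C)(C(C)C)C(C)C)c1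
F7 | step 3 | 4-(benzyloxy)-3-[4-(bromomethyl)phenoxy]benzaldehyde, the benzylic bromide | O=Cc1ccc(OCc2ccccc2)c(Oc2ccc(CBr)cc2)c1
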